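**Assumption (one line):** germacranolide numbering is used throughout (C6 = lactone O–CH, C7 = ring-fusion CH, C8/C9 = the two acyloxy carbons, C10 = ring carbon bearing CO2Me, C11–C13 = methylene-lactone carbons, C2′ = side-chain carbinol), and both ring C=C bonds are taken as ring-cis exactly as the SMILES encodes them.

## Retrosynthetic overview

1. Target ⇒ (C–O) catalyst-controlled α-hydroxylation of an 8-O-(2-methylacetoacetyl) ester ⇒ (C–O) acylation of the 8-hydroxy germacranolide.
2. 8-Hydroxy germacranolide ⇒ Cr(II) macro-allylation of a (Z)-enal by a 2-(bromomethyl)enoate: the ten-membered carbocycle forms first, and the γ-lactone C6–O bond closes in the same operation.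
3. Key C–O bond: the C9–O isobutyrate, made by stereoinvertive, neighbouring-group-relayed opening of a C8–C9 epoxide; the same event frees O8–H and unveils the allylic bromide.
4. Epoxide (sets C8, C9) ⇒ organocatalytic epoxidation of a dienal, then Morita–Baylis–Hillman addition of methyl acrylate (C11–C13).
5. Dienal ⇒ Suzuki coupling and bromo-Wittig olefination on a (Z)-aldehyde cut from nerol, which brings in both ring olefins with the required geometry.

## Route

Step 1
Reactants: 1 nerol
Product: 2 neryl 4-methoxybenzyl ether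
Conditions: NaH, PMBCl, n-Bu4NI (cat.), THF, 0 °C → rt
Reagents that add atoms: 4-methoxybenzyl chloride, COc1ccc(CCl)cc1
Why: Williamson etherification of the primary allylic alkoxide; no stereocentre is formed and the (Z)-olefin is untouched.

Step 2
Reactants: 2 neryl 4-methoxybenzyl ether
Product: 4 (4Z)-6-[(4-methoxybenzyl)oxy]-4-methylhex-4-enal, via epoxide 3 (not isolated)
Conditions: mCPBA, CH2Cl2, −20 °C; then H5IO6, THF/H2O, 0 °C
Reagents that add atoms: mCPBA, OOC(=O)c1cccc(Cl)c1
Why: Prilezhaev epoxidation prefers the distal, more electron-rich trisubstituted olefin (the proximal one is deactivated by the allylic oxygen), and periodic acid cleavage of the epoxide via its diol gives the aldehyde with the epoxide oxygen retained on C1.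

Step 3
Reactants: 4 (4Z)-6-[(4-methoxybenzyl)oxy]-4-methylhex-4-enal; 5 methyl (triphenylphosphoranylidene)acetate
Product: 7 methyl (2Z,6Z)-2-bromo-8-[(4-methoxybenzyl)oxy]-6-methylocta-2,6-dienoate, via bromo ylide 6 (not isolated)
Conditions: 5, NBS, CH2Cl2, −20 °C; then 4, rt
Reagents that add atoms: N-bromosuccinimide, BrN1C(=O)CCC1=O
Why: Wittig olefination with the α-bromo stabilised ylide made in situ places the alkyl chain trans to the ester (the (Z)-α-bromoenoate), which fixes the C1=C10 geometry of the target.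

Step 4
Reactants: 7 methyl (2Z,6Z)-2-bromo-8-[(4-methoxybenzyl)oxy]-6-methylocta-2,6-dienoate; 8 (E)-3,3-diethoxyprop-1-enylboronic acid pinacol ester
Product: 10 methyl (2E,6Z)-8-[(4-methoxybenzyl)oxy]-6-methyl-2-[(1E)-3-oxoprop-1-enyl]octa-2,6-dienoate, via diethyl acetal 9 (not isolated)
Conditions: Pd(dppf)Cl2 (5 mol%), K3PO4, THF/H2O, 45 °C; then 1 M HCl, THF, 0 °C
Reagents that add atoms: water, O
Why: Suzuki–Miyaura coupling is stereoretentive at both alkenyl partners, and the acidic work-up hydrolyses the acetal to the (E)-enal.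

Step 5
Reactants: 10 methyl (2E,6Z)-8-[(4-methoxybenzyl)oxy]-6-methyl-2-[(1E)-3-oxoprop-1-enyl]octa-2,6-dienoate
Product: 11 methyl (2E,6Z)-2-[(2S,3R)-3-formyloxiran-2-yl]-8-[(4-methoxybenzyl)oxy]-6-methylocta-2,6-dienoate
Conditions: (R)-2-{bis[3,5-bis(trifluoromethyl)phenyl](trimethylsilyloxy)methyl}pyrrolidine (10 mol%), 35% aq. H2O2, CH2Cl2, rt
Reagents that add atoms: hydrogen peroxide, OO
Why: Jørgensen-type iminium/enamine epoxidation is nucleophilic, so it touches only the enal C8=C9 bond (not the electron-rich C4=C5), and the catalyst's shielding of one iminium face gives the trans epoxide with C8 R and C9 S.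

Step 6
Reactants: 11 methyl (2E,6Z)-2-[(2S,3R)-3-formyloxiran-2-yl]-8-[(4-methoxybenzyl)oxy]-6-methylocta-2,6-dienoate; 12 methyl acrylate
Product: 13 methyl (2E,6Z)-2-{(2S,3S)-3-[1-hydroxy-2-(methoxycarbonyl)prop-2-en-1-yl]oxiran-2-yl}-8-[(4-methoxybenzyl)oxy]-6-methylocta-2,6-dienoate (both C7 carbinol epimers)
Conditions: methyl acrylate (excess), DABCO (0.5 equiv), DMSO, rt
Reagents that add atoms: none
Why: Morita–Baylis–Hillman addition to the activated α,β-epoxy aldehyde installs C11–C13; the new C7 carbinol centre need not be controlled because C7 becomes sp2 in the next step.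

Step 7
Reactants: 13 Morita–Baylis–Hillman adduct; 14 isobutyric anhydride
Product: 18 methyl (2E,6Z)-2-[(1R,2S,3Z)-4-(bromomethyl)-2-hydroxy-5-methoxy-1-(2-methylpropanoyloxy)-5-oxopent-3-en-1-yl]-8-[(4-methoxybenzyl)oxy]-6-methylocta-2,6-dienoate, via O7 isobutyrate 15 (not isolated), via dioxanylium triflate 16 (not isolated), via silyl ether 17 (not isolated)
Conditions: (i-PrCO)2O, TMSOTf (5 mol%), CH2Cl2, −78 °C; TMSOTf (1.1 equiv), −78 → −40 °C; n-Bu4NBr, −40 → 0 °C; aq. citric acid
Reagents that add atoms: tetrabutylammonium bromide, CCCC[N+](CCCC)(CCCC)CCCC.[Br-]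
Why: Proposed new method: an acyloxonium-relay epoxide opening in which TMSOTf-catalysed acylation first gives the O7 isobutyrate, whose carbonyl oxygen then opens the silyl-activated epoxide at the allylic C9 (C8 is inductively deactivated by the neighbouring acyloxy carbon) through a six-membered 1,3-dioxan-2-ylium ion with inversion at C9, and bromide collapses this ion by SN2′ attack at the acrylate CH2, so the isobutyrate is transposed from O7 to O9 (9R), C8 keeps its epoxide oxygen (8S) and the (Z)-allylic bromide is unveiled in one flask; the closest known reactions are neighbouring-group (acyloxonium/ortho-ester) opening of epoxy esters, endo-selective opening of vinyl epoxides at the allylic carbon, and SN2′ halide displacement of Morita–Baylis–Hillman esters.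

Step 8
Reactants: 18 allylic bromide
Product: 20 methyl (2E,6Z)-2-[(1R,2S,3Z)-4-(bromomethyl)-2-hydroxy-5-methoxy-1-(2-methylpropanoyloxy)-5-oxopent-3-en-1-yl]-6-methyl-8-oxoocta-2,6-dienoate, via allylic alcohol 19 (not isolated)
Conditions: DDQ, CH2Cl2/pH 7 buffer, 0 °C; then TEMPO (10 mol%), PhI(OAc)2, rt
Reagents that add atoms: none
Why: Oxidative PMB cleavage followed by TEMPO/PhI(OAc)2 oxidation, which is selective for the primary allylic alcohol over the secondary C8–OH and gives the (Z)-enal without isomerisation.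

Step 9
Reactants: 20 (Z)-enal allylic bromide
Product: 22 8-hydroxy germacranolide (6R,7R,8S,9R; same spatial arrangement as the target), via seco hydroxy ester 21 (not isolated)
Conditions: CrCl2 (8 equiv), THF (3 mM, slow addition), rt; aq. NH4Cl
Reagents that add atoms: none
Why: Nozaki–Hiyama-type Cr(II) Barbier macro-allylation, the ring closure used for other germacranolides, forms C6–C7 through a chair-like allylchromium transition state (anti adduct, hence trans lactone), with the aldehyde approaching C7 anti to C9 in the A1,3-minimised conformer (H8 eclipsing the allyl unit), and the C6 alkoxide then lactonises onto the acrylate ester.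

Step 10
Reactants: 22 8-hydroxy germacranolide; 23 tert-butyl 2-methyl-3-oxobutanoate
Product: 25 8-O-(2-methyl-3-oxobutanoyl) germacranolide (both C2′ epimers), via acetyl(methyl)ketene 24 (not isolated)
Conditions: 23 (3 equiv), toluene, 105 °C, t-BuOH distilled off
Reagents that add atoms: none
Why: Thermal retro-ene loss of tert-butanol from the β-keto ester gives an acylketene that acylates the hindered C8–OH under neutral conditions (acylketene transacetoacetylation), leaving the methylene lactone untouched.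

Step 11
Reactants: 25 8-O-(2-methyl-3-oxobutanoyl) germacranolide
Product: 26 CNP0280649.1 (6R,7S,8S,9R,2′S)
Conditions: [TiCl2((R,R)-1-naphthyl-TADDOLato)(MeCN)2] (10 mol%), 3-phenyl-2-(phenylsulfonyl)oxaziridine, CH2Cl2, rt
Reagents that add atoms: 3-phenyl-2-(phenylsulfonyl)oxaziridine, O=S(=O)(c1ccccc1)N1OC1c1ccccc1
Why: Ti(TADDOLato)-catalysed electrophilic α-hydroxylation of the chelated β-keto ester enolate, in which both C2′ epimers converge on one planar enolate and oxygen is delivered to its Si face to give 2′S; the assignment of the (R,R)-ligand to this face is a design assumption and would be fixed on a model ester.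

## Compound list

1 | nerol, (2Z)-3,7-dimethylocta-2,6-dien-1-ol | OC/C=C(/C)CCC=C(C)C | starting material
2 | neryl 4-methoxybenzyl ether, 1-({[(2Z)-3,7-dimethylocta-2,6-dien-1-yl]oxy}methyl)-4-methoxybenzene | COc1ccc(COC/C=C(/C)CCC=C(C)C)cc1 | intermediate
3 | 3-{(3Z)-5-[(4-methoxybenzyl)oxy]-3-methylpent-3-en-1-yl}-2,2-dimethyloxirane (racemic) | COc1ccc(COC/C=C(/C)CCC2OC2(C)C)cc1 | intermediate (not isolated)
4 | (4Z)-6-[(4-methoxybenzyl)oxy]-4-methylhex-4-enal | COc1ccc(COC/C=C(/C)CCC=O)cc1 | intermediate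
5 | methyl (triphenylphosphoranylidene)acetate | COC(=O)C=P(c1ccccc1)(c1ccccc1)c1ccccc1 | starting material
6 | methyl bromo(triphenylphosphoranylidene)acetate | COC(=O)C(Br)=P(c1ccccc1)(c1ccccc1)c1ccccc1 | intermediate (not isolated)
7 | methyl (2Z,6Z)-2-bromo-8-[(4-methoxybenzyl)oxy]-6-methylocta-2,6-dienoate | COc1ccc(COC/C=C(/C)CC/C=C(/C(=O)OC)Br)cc1 | intermediate
8 | 2-[(1E)-3,3-diethoxyprop-1-en-1-yl]-4,4,5,5-tetramethyl-1,3,2-dioxaborolane | CCOC(OCC)/C=C/B1OC(C)(C)C(C)(C)O1 | starting material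
9 | methyl (2E,6Z)-2-[(1E)-3,3-diethoxyprop-1-enyl]-8-[(4-methoxybenzyl)oxy]-6-methylocta-2,6-dienoate | COc1ccc(COC/C=C(/C)CC/C=C(/C(=O)OC)\C=C\C(OCC)OCC)cc1 | intermediate (not isolated)
10 | methyl (2E,6Z)-8-[(4-methoxybenzyl)oxy]-6-methyl-2-[(1E)-3-oxoprop-1-enyl]octa-2,6-dienoate | COc1ccc(COC/C=C(/C)CC/C=C(/C(=O)OC)\C=C\C=O)cc1 | intermediate
11 | methyl (2E,6Z)-2-[(2S,3R)-3-formyloxiran-2-yl]-8-[(4-methoxybenzyl)oxy]-6-methylocta-2,6-dienoate (C8 R, C9 S) | COc1ccc(COC/C=C(/C)CC/C=C(/C(=O)OC)[C@@H]2O[C@H]2C=O)cc1 | intermediate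
12 | methyl acrylate | C=CC(=O)OC | starting material
13 | methyl (2E,6Z)-2-{(2S,3S)-3-[1-hydroxy-2-(methoxycarbonyl)prop-2-en-1-yl]oxiran-2-yl}-8-[(4-methoxybenzyl)oxy]-6-methylocta-2,6-dienoate, both C7 epimers | COc1ccc(COC/C=C(/C)CC/C=C(/C(=O)OC)[C@@H]2O[C@H]2C(O)C(=C)C(=O)OC)cc1 | intermediate
14 | isobutyric anhydride (2-methylpropanoic anhydride) | CC(C)C(=O)OC(=O)C(C)C | starting material
15 | O7 isobutyrate of 13 (carbinol OH esterified, epoxide as in 13) | COc1ccc(COC/C=C(/C)CC/C=C(/C(=O)OC)[C@@H]2O[C@H]2C(OC(=O)C(C)C)C(=C)C(=O)OC)cc1 | intermediate (not isolated)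
16 | 2-isopropyl-1,3-dioxan-2-ylium triflate bridging O7 and O9, C8 bearing OSiMe3, C9 inverted relative to 13 | COc1ccc(COC/C=C(/C)CC/C=C(/C(=O)OC)[C@H]2OC(C(C)C)=[O+]C(C(=C)C(=O)OC)[C@@H]2O[Si](C)(C)C)cc1.[O-]S(=O)(=O)C(F)(F)F | intermediate (not isolated)
17 | 8-O-trimethylsilyl ether of 18 | COc1ccc(COC/C=C(/C)CC/C=C(/C(=O)OC)[C@@H](OC(=O)C(C)C)[C@@H](O[Si](C)(C)C)/C=C(\CBr)C(=O)OC)cc1 | intermediate (not isolated)
18 | methyl (2E,6Z)-2-[(1R,2S,3Z)-4-(bromomethyl)-2-hydroxy-5-methoxy-1-(2-methylpropanoyloxy)-5-oxopent-3-en-1-yl]-8-[(4-methoxybenzyl)oxy]-6-methylocta-2,6-dienoate (C8 S, C9 R) | COc1ccc(COC/C=C(/C)CC/C=C(/C(=O)OC)[C@@H](OC(=O)C(C)C)[C@@H](O)/C=C(\CBr)C(=O)OC)cc1 | intermediate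
19 | 8-hydroxy analogue of 18 at the chain terminus (PMB removed): methyl (2E,6Z)-2-[(1R,2S,3Z)-4-(bromomethyl)-2-hydroxy-5-methoxy-1-(2-methylpropanoyloxy)-5-oxopent-3-en-1-yl]-8-hydroxy-6-methylocta-2,6-dienoate | OC/C=C(/C)CC/C=C(/C(=O)OC)[C@@H](OC(=O)C(C)C)[C@@H](O)/C=C(\CBr)C(=O)OC | intermediate (not isolated)
20 | methyl (2E,6Z)-2-[(1R,2S,3Z)-4-(bromomethyl)-2-hydroxy-5-methoxy-1-(2-methylpropanoyloxy)-5-oxopent-3-en-1-yl]-6-methyl-8-oxoocta-2,6-dienoate | O=C/C=C(/C)CC/C=C(/C(=O)OC)[C@@H](OC(=O)C(C)C)[C@@H](O)/C=C(\CBr)C(=O)OC | intermediate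
21 | seco hydroxy ester: ten-membered carbocycle with 6-OH, 8-OH, 9-isobutyrate, 7-[1-(methoxycarbonyl)vinyl], 10-CO2Me, ring olefins ring-cis, configured as in 22 | C=C(C(=O)OC)[C@H]1[C@H](O)/C=C(/C)CC/C=C(/C(=O)OC)[C@@H](OC(=O)C(C)C)[C@H]1O | intermediate (not isolated)
22 | 8-hydroxy germacranolide: target lacking the O8 acyl group (6R,7R,8S,9R; spatial arrangement as in target) | C=C1C(=O)O[C@@H]2/C=C(/C)CC/C=C(/C(=O)OC)[C@@H](OC(=O)C(C)C)[C@@H](O)[C@@H]12 | intermediate
23 | tert-butyl 2-methyl-3-oxobutanoate | CC(=O)C(C)C(=O)OC(C)(C)C | starting material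
24 | acetyl(methyl)ketene, 2-methyl-3-oxobut-1-en-1-one | CC(=O)C(C)=C=O | intermediate (not isolated)
25 | 8-O-(2-methyl-3-oxobutanoyl) germacranolide (6R,7S,8S,9R), both C2′ epimers | C=C1C(=O)O[C@@H]2/C=C(/C)CC/C=C(/C(=O)OC)[C@@H](OC(=O)C(C)C)[C@@H](OC(=O)C(C)C(C)=O)[C@@H]12 | intermediate
26 | CNP0280649.1 (6R,7S,8S,9R,2′S) | C=C1C(=O)O[C@@H]2/C=C(/C)CC/C=C(/C(=O)OC)[C@@H](OC(=O)C(C)C)[C@@H](OC(=O)[C@@](C)(O)C(C)=O)[C@@H]12 | target

## Step count and risk

Total step count: 11, with the one-pot two-stage operations in steps 2, 3, 4, 7 and 8 each counted as one step. Longest linear sequence: 11 steps, from nerol (1) to 26; all other reactants are bought.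

The three steps most likely to fail:

**Step 7 (the proposed new relay).** It can fail in three ways: the ester carbonyl may attack C8 in a five-membered mode, the acrylate carbonyl may compete as the internal nucleophile, or bromide may open the epoxide directly. The fallback uses known chemistry and sets out from 13. Titanium-assisted opening with isobutyric acid (Ti(OiPr)4, i-PrCO2H, CH2Cl2, rt; the Sharpless C3-selective opening of 2,3-epoxy alcohols) delivers the carboxylate to C9 with inversion and gives the triol mono-isobutyrate F1. NBS/Me2S in CH2Cl2 at −20 to 0 °C then converts only the activated Baylis–Hillman carbinol of F1 into the rearranged (Z)-allylic bromide, and the route is rejoined at 18.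

**Step 9 (macrocyclisation).** The risks are oligomerisation, the wrong C6/C7 diastereomer, and interference by the free 8-OH (chelation to chromium, O-alkylation by the allylic bromide, or lactonisation onto the C10 ester). The fallback sets out from 20. TESOTf/2,6-lutidine (CH2Cl2, −78 °C) gives the 8-O-triethylsilyl bromo enal F2, which removes the hydroxyl from play. A palladium(0)/diethylzinc umpolung allylation under high dilution (Pd(PPh3)4, Et2Zn, THF; the ring-closing method used for ten-membered germacrene rings) then gives, after lactonisation, the 8-O-triethylsilyl germacranolide F3. HF·pyridine removes the silyl group and the route is rejoined at 22.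

**Step 5 (organocatalytic epoxidation).** The cross-conjugated dienal may suffer 1,6-addition of peroxide or react with low enantioselectivity. The fallback sets out from 10. Luche reduction (NaBH4, CeCl3, MeOH, −40 °C) gives the dienol F4. Sharpless asymmetric epoxidation (Ti(OiPr)4, L-(+)-diethyl tartrate, t-BuOOH, 4 Å MS, CH2Cl2, −20 °C), which is directed only to the allylic-alcohol olefin, gives the (2S,3S)-epoxy alcohol F5. Dess–Martin oxidation of F5 rejoins the route at 11.

## Further compounds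

F1 | step 7 | triol mono-isobutyrate: 13 with the epoxide opened at C9 by isobutyrate (C7-OH, C8-OH free; 8S,9R; both C7 epimers) | COc1ccc(COC/C=C(/C)CC/C=C(/C(=O)OC)[C@@H](OC(=O)C(C)C)[C@@H](O)C(O)C(=C)C(=O)OC)cc1
F2 | step 9 | 8-O-triethylsilyl ether of 20 | O=C/C=C(/C)CC/C=C(/C(=O)OC)[C@@H](OC(=O)C(C)C)[C@@H](O[Si](CC)(CC)CC)/C=C(\CBr)C(=O)OC
F3 | step 9 | 8-O-triethylsilyl ether of 22 | C=C1C(=O)O[C@@H]2/C=C(/C)CC/C=C(/C(=O)OC)[C@@H](OC(=O)C(C)C)[C@@H](O[Si](CC)(CC)CC)[C@@H]12
F4 | step 5 | methyl (2E,6Z)-2-[(1E)-3-hydroxyprop-1-enyl]-8-[(4-methoxybenzyl)oxy]-6-methylocta-2,6-dienoate | COc1ccc(COC/C=C(/C)CC/C=C(/C(=O)OC)\C=C\CO)cc1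
F5 | step 5 | methyl (2E,6Z)-2-[(2S,3S)-3-(hydroxymethyl)oxiran-2-yl]-8-[(4-methoxybenzyl)oxy]-6-methylocta-2,6-dienoate | COc1ccc(COC/C=C(/C)CC/C=C(/C(=O)OC)[C@@H]2O[C@H]2CO)cc1
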